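**Strategy.** The target is cut at the oxepane O1–C2 bond and the cyclohexane C5a–C6 bond of its benzoxepine half, so that this whole trans-fused bicycle (C3, C5a, C6, C9a) is folded last from an acyclic bis-epoxide chain that already carries the finished hydroazulene. One silyl-triflate-triggered epoxide-opening cascade, ended by a regiodefined (Z)-silyl enol ether, forms both rings and sets C5a, C6 and C9a, with C3 carried in from the epoxide. Its precursor comes from cross-metathesis of a carvone-derived allyl hydroazulenol with a geranylacetone-derived bis-epoxy vinyl ketone and 1,4-hydrosilylation; methyl addition to the resulting ketone completes the target.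

Key step: step 21

Remark: locants in the text are those of the final skeleton (1-benzoxepine: O1, C2, C3, C5a, C6, C7, C9a; azulene: C1, C3a, C4, C5, C6, C8a); the D-fructose-derived Shi ketone is taken to give (R,R)-epoxides from E-trisubstituted alkenes, and a TBS ether is used where a tetrahydropyranyl ether would serve equally.

Step 1
Reactants: 1 (R)-(−)-carvone
Product: 2 (1R,4R,6R)-1-methyl-4-(prop-1-en-2-yl)-7-oxabicyclo[4.1.0]heptan-2-one
Conditions: 30% H2O2, NaOH (cat.), MeOH, 0 °C
Reagents that add atoms: hydrogen peroxide, OO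
Why: Weitz–Scheffer nucleophilic epoxidation touches only the enone C=C, and the hydroperoxide should add anti to the isopropenyl group, which sets both epoxide carbons.

Step 2
Reactants: 2 (1R,4R,6R)-carvone oxide
Product: 3 (2S,3R,5R)-2-chloro-3-hydroxy-2-methyl-5-(prop-1-en-2-yl)cyclohexan-1-one
Conditions: LiCl, CF3CO2H, THF, 23 °C
Reagents that add atoms: lithium chloride, [Li+].[Cl-]
Why: acid-promoted SN2 opening of the α,β-epoxy ketone by chloride at the α-carbon with inversion should give the α-chloro-β-hydroxy ketone with Cl anti to OH.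

Step 3
Reactants: 3 chlorohydrin
Product: 4 (2S,3R,5R)-3-[(tert-butyldimethylsilyl)oxy]-2-chloro-2-methyl-5-(prop-1-en-2-yl)cyclohexan-1-one
Conditions: TBSOTf, 2,6-lutidine, CH2Cl2, −78 °C
Reagents that add atoms: tert-butyldimethylsilyl triflate, CC(C)(C)[Si](C)(C)OS(=O)(=O)C(F)(F)F
Why: O-silylation of the secondary alcohol prevents re-closure to the epoxide under the basic conditions of step 4 and touches no stereocentre.

Step 4
Reactants: 4 silyl-protected chlorohydrin
Product: 6 methyl (1R,2S,3R,5R)-3-[(tert-butyldimethylsilyl)oxy]-2-methyl-5-(prop-1-en-2-yl)cyclopentane-1-carboxylate, via cyclopropanone 5 (not isolated)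
Conditions: NaOMe, MeOH, 0 °C
Reagents that add atoms: sodium methoxide, C[O-].[Na+]
Why: Favorskii ring contraction, in which the C6 enolate displaces the tertiary chloride with inversion to give 5 and methoxide opening leaves the ester cis to the isopropenyl group (C1 and C5 fixed by the substrate, C2 protonated with retention and later destroyed).

Step 5
Reactants: 6 cyclopentane ester
Product: 7 [(1R,2S,3R,5R)-3-[(tert-butyldimethylsilyl)oxy]-2-methyl-5-(prop-1-en-2-yl)cyclopentyl]methanol
Conditions: LiAlH4, THF, 0 °C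
Reagents that add atoms: none
Why: hydride reduction of the ester to the primary alcohol removes the only epimerisable centre (C1, cis to isopropenyl) before any further base is used.

Step 6
Reactants: 7 primary alcohol
Product: 8 tert-butyl{[(1R,2S,3R,4R)-3-(iodomethyl)-2-methyl-4-(prop-1-en-2-yl)cyclopentyl]oxy}dimethylsilane
Conditions: I2, PPh3, imidazole, CH2Cl2, 0 → 23 °C
Reagents that add atoms: iodine, II
Why: Appel-type iodination of the primary alcohol via the alkoxyphosphonium salt, with no stereocentre involved.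

Step 7
Reactants: 8 primary iodide
Product: 9 dimethyl {4-[(1R,2S,3R,5R)-3-[(tert-butyldimethylsilyl)oxy]-2-methyl-5-(prop-1-en-2-yl)cyclopentyl]-2-oxobutyl}phosphonate
Conditions: dimethyl (2-oxopropyl)phosphonate, NaH then n-BuLi, THF, 0 °C; then 8, 0 → 23 °C
Reagents that add atoms: dimethyl (2-oxopropyl)phosphonate, CC(=O)CP(=O)(OC)OC
Why: γ-alkylation of the β-ketophosphonate dianion at its terminal carbon by SN2 on the saturated (non-allylic) iodide adds the future ring carbons C7, C6 and C5.

Step 8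
Reactants: 9 β-ketophosphonate
Product: 10 5-[(1R,2S,3R,5R)-3-[(tert-butyldimethylsilyl)oxy]-2-methyl-5-(prop-1-en-2-yl)cyclopentyl]pent-1-en-3-one
Conditions: 37% aq. HCHO, K2CO3, THF/H2O, 23 °C
Reagents that add atoms: formaldehyde, C=O
Why: Horner–Wadsworth–Emmons olefination with formaldehyde converts the β-ketophosphonate into the vinyl ketone.

Step 9
Reactants: 10 vinyl ketone
Product: 11 (1S,2R,3aR,8aR)-2-[(tert-butyldimethylsilyl)oxy]-1,4-dimethyl-1,2,3,3a,8,8a-hexahydroazulen-6(7H)-one
Conditions: Hoveyda–Grubbs II (5 mol %), toluene, 80 °C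
Reagents that add atoms: none
Why: ring-closing metathesis of the isopropenyl group with the vinyl ketone closes the cycloheptenone as a β-methyl enone, and the cis chains on the cyclopentane (step 4) dictate the cis ring fusion (3aR,8aR).

Step 10
Reactants: 11 silyloxy enone
Product: 12 (1S,2R,3aR,8aR)-2-hydroxy-1,4-dimethyl-1,2,3,3a,8,8a-hexahydroazulen-6(7H)-one
Conditions: TBAF, THF, 0 °C
Reagents that add atoms: none
Why: fluoride cleavage of the silyl ether frees the secondary alcohol without touching the enone.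

Step 11
Reactants: 12 hydroxy enone
Product: 13 (3aR,8aR)-1,4-dimethyl-3,3a,8,8a-tetrahydroazulen-6(7H)-one
Conditions: Martin sulfurane, CH2Cl2, 23 °C
Reagents that add atoms: none
Why: E2-type dehydration through the alkoxysulfurane should remove the anti-periplanar tertiary C1–H to give the trisubstituted (Zaitsev) cyclopentene under neutral conditions that leave the enone and the ring fusion untouched.

Step 12
Reactants: 13 β-methyl cycloheptenone
Product: 15 (3aR,5R,8aR)-5-[(dimethylamino)methyl]-1,4,4-trimethyl-3,3a,4,5,8,8a-hexahydroazulen-6(7H)-one, via silyl enol ether 14 (not isolated)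
Conditions: Me2CuLi (from MeLi, CuI), TMSCl, THF, −78 → −20 °C; then CH2=NMe2+ I−, CH2Cl2, 23 °C
Reagents that add atoms: methyllithium, C[Li]; Eschenmoser's salt, C=[N+](C)C.[I-]
Why: TMSCl-accelerated cuprate 1,4-addition creates the C4 gem-dimethyl carbon (no new stereocentre) and fixes the enol ether regiospecifically towards C5, where Mannich aminomethylation then occurs (C5 configuration inconsequential).

Step 13
Reactants: 15 Mannich base
Product: 17 (3aR,8aR)-1,4,4-trimethyl-5-methylidene-3,3a,4,5,8,8a-hexahydroazulen-6(7H)-one, via ammonium iodide 16 (not isolated)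
Conditions: MeI, Et2O, 23 °C; then aq. NaHCO3, CH2Cl2
Reagents that add atoms: none
Why: N-quaternisation followed by E1cB (Hofmann-type) loss of trimethylamine gives the α-methylene ketone and erases the C5 stereocentre.

Step 14
Reactants: 17 α-methylene ketone
Product: 19 (3aR,5R,8aR)-1,4,4-trimethyl-5-(prop-2-en-1-yl)-3,3a,4,5,8,8a-hexahydroazulen-6(7H)-one, via magnesium enolate 18 (not isolated)
Conditions: CH2=CHMgBr, CuI (10 mol %), THF, −78 °C; then 2,6-di-tert-butyl-4-methylphenol, −78 °C; cold aq. NH4Cl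
Reagents that add atoms: vinylmagnesium bromide, C=C[Mg]Br
Why: copper-catalysed conjugate addition to the unhindered exocyclic methylene gives the C5–C6 enolate regiospecifically, and kinetic protonation by the bulky phenol from the convex face (that of H3a and H8a, away from the cyclopentene) should set (5R).

Step 15
Reactants: 19 allyl ketone
Product: 20 (3aR,5R,6S,8aR)-1,4,4,6-tetramethyl-5-(prop-2-en-1-yl)-3,3a,4,5,6,7,8,8a-octahydroazulen-6-ol
Conditions: MeLi, CeCl3 (MeCeCl2), THF, −78 °C
Reagents that add atoms: methyllithium, C[Li]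
Why: organocerium 1,2-addition (low basicity, so C5 is not epimerised) should occur from the convex face anti to the adjacent C5 allyl group, giving the (6S) carbinol and locking C5.

Step 16
Reactants: 21 (E)-geranylacetone
Product: 22 (5R,6R,9R)-5,6:9,10-diepoxy-6,10-dimethylundecan-2-one
Conditions: D-fructose-derived Shi ketone (30 mol %), Oxone, K2CO3, Bu4NHSO4, MeCN/dimethoxymethane/aq. buffer (pH 10.5), 0 °C
Reagents that add atoms: potassium peroxymonosulfate (Oxone), [K+].[O-]S(=O)(=O)OO
Why: Shi asymmetric epoxidation, in which the chiral dioxirane epoxidises both trisubstituted alkenes through the spiro transition state with the same facial sense and leaves the methyl ketone alone.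

Step 17
Reactants: 22 bis-epoxy methyl ketone
Product: 24 (6R,7R,10R)-1-(dimethylamino)-6,7:10,11-diepoxy-7,11-dimethyldodecan-3-one, via lithium enolate 23 (not isolated)
Conditions: LDA, THF, −78 °C; then CH2=NMe2+ I−, −78 → 0 °C
Reagents that add atoms: Eschenmoser's salt, C=[N+](C)C.[I-]
Why: kinetic deprotonation of the methyl ketone at its methyl group and Mannich reaction of the enolate add one carbon without touching the epoxides.

Step 18
Reactants: 24 Mannich base
Product: 26 (6R,7R,10R)-6,7:10,11-diepoxy-7,11-dimethyldodec-1-en-3-one, via ammonium iodide 25 (not isolated)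
Conditions: MeI, Et2O, 23 °C; then aq. NaHCO3, CH2Cl2
Reagents that add atoms: none
Why: quaternisation and E1cB elimination of trimethylamine give the vinyl ketone under conditions too mild to open the epoxides.

Step 19
Reactants: 20 allyl hydroazulenol; 26 bis-epoxy vinyl ketone
Product: 27 (2E,7R,8R,11R)-7,8:11,12-diepoxy-1-[(3aR,5R,6S,8aR)-6-hydroxy-1,4,4,6-tetramethyl-3,3a,4,5,6,7,8,8a-octahydroazulen-5-yl]-8,12-dimethyltridec-2-en-4-one
Conditions: Hoveyda–Grubbs II (10 mol %), 26 (2.5 equiv), CH2Cl2, 40 °C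
Reagents that add atoms: none
Why: olefin cross-metathesis of the terminal allyl group (type I) with the vinyl ketone (type II) should give the (E)-enone under neutral conditions that spare the epoxides, the trisubstituted cyclopentene and the tertiary alcohol.

Step 20
Reactants: 27 (E)-enone
Product: 28 (3Z,7R,8R,11R)-7,8:11,12-diepoxy-1-[(3aR,5R,6S,8aR)-6-hydroxy-1,4,4,6-tetramethyl-3,3a,4,5,6,7,8,8a-octahydroazulen-5-yl]-8,12-dimethyl-4-(triethylsilyloxy)tridec-3-ene
Conditions: Et3SiH (1.2 equiv), RhCl(PPh3)3 (2 mol %), benzene, 50 °C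
Reagents that add atoms: triethylsilane, CC[SiH](CC)CC
Why: rhodium-catalysed 1,4-hydrosilylation of the enone through its s-cis conformer gives the (Z)-silyl enol ether regiospecifically at the carbon that becomes C6 of the benzoxepine.

Step 21
Reactants: 28 bis-epoxy (Z)-silyl enol ether
Product: 32 (3R,5aR,6R,9aR)-3-hydroxy-6-{2-[(3aR,5R,6S,8aR)-6-hydroxy-1,4,4,6-tetramethyl-3,3a,4,5,6,7,8,8a-octahydroazulen-5-yl]ethyl}-2,2,5a-trimethyloctahydro-1-benzoxepin-7(2H)-one, via tertiary silyl ether 29 (not isolated), via epoxonium triflate 30 (not isolated), via bis-silyl ether 31 (not isolated)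
Conditions: TMSOTf (2.2 equiv), 2,6-di-tert-butyl-4-methylpyridine (3 equiv), CH2Cl2, −78 °C; aq. NaHCO3; then PPTS, MeOH, 23 °C
Reagents that add atoms: none
Why: Fast O-silylation of the tertiary carbinol gives 29, Me3Si+ then activates the terminal epoxide, the oxygen of the neighbouring epoxide opens it at the tertiary carbon to give the bicyclic epoxonium ion 30, and the (Z)-silyl enol ether carbon breaks the tertiary C5a–O bond of 30 with loss of Et3SiOTf to give 31, whose silyl ethers are cleaved by acidic methanol. The closest known reaction type is the Lewis-acid-promoted tandem oxa-/carbacyclization of 1,5-bis-epoxides terminated by an enol silane (biomimetic epoxide-opening cascade). The oxepane closes by 7-endo opening of the activated epoxide at its tertiary carbon (C2) by the epoxide oxygen, and the cyclohexanone closes by 6-endo anti attack of the enol carbon on the tertiary epoxonium carbon through a chair transition state. C3 and C9a keep the configuration of the two Shi epoxides because their C–O bonds are never broken, C5a is inverted by the anti attack so that the ring fusion becomes trans, and C6 follows from the Z enol geometry in the chair, which places the side chain equatorial and cis to the C5a methyl. The step needs endo rather than exo opening in both events and reaction at the epoxides rather than elsewhere: the trisubstituted epoxides put the developing positive charge on their tertiary carbons, triflate and the hindered pyridine are non-nucleophilic, and 29 contains neither a ketone nor a free hydroxyl that could intercept the enol ether or the cation.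

Step 22
Reactants: 32 hydroxy ketone
Product: 33 target (3R,5aR,6R,7S,9aR)-6-{2-[(3aR,5R,6S,8aR)-6-hydroxy-1,4,4,6-tetramethyl-3,3a,4,5,6,7,8,8a-octahydroazulen-5-yl]ethyl}-2,2,5a,7-tetramethyldecahydro-1-benzoxepine-3,7-diol
Conditions: MeLi, CeCl3 (MeCeCl2, 5 equiv), THF, −78 °C; aq. NH4Cl
Reagents that add atoms: methyllithium, C[Li]
Why: organocerium 1,2-addition to the cyclohexanone should occur equatorially, avoiding the 1,3-diaxial C5a methyl, to give the axial (7S) tertiary alcohol cis to the equatorial C6 side chain, while the two free hydroxyls are simply carried as alkoxides.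

**Compound list**

1 | (R)-(−)-carvone | CC1=CC[C@H](CC1=O)C(C)=C | starting material
2 | (1R,4R,6R)-1-methyl-4-(prop-1-en-2-yl)-7-oxabicyclo[4.1.0]heptan-2-one | O=C1C[C@H](C(C)=C)C[C@H]2O[C@@]12C | intermediate
3 | (2S,3R,5R)-2-chloro-3-hydroxy-2-methyl-5-(prop-1-en-2-yl)cyclohexan-1-one | O=C1C[C@H](C(C)=C)C[C@@H](O)[C@]1(C)Cl | intermediate
4 | (2S,3R,5R)-3-[(tert-butyldimethylsilyl)oxy]-2-chloro-2-methyl-5-(prop-1-en-2-yl)cyclohexan-1-one | O=C1C[C@H](C(C)=C)C[C@@H](O[Si](C)(C)C(C)(C)C)[C@]1(C)Cl | intermediate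
5 | cyclopropanone: 2-[(tert-butyldimethylsilyl)oxy]-1-methyl-4-(prop-1-en-2-yl)bicyclo[3.1.0]hexan-6-one, carbonyl bridge cis to isopropenyl | C[C@]12[C@H](O[Si](C)(C)C(C)(C)C)C[C@@H](C(C)=C)[C@H]1C2=O | intermediate (not isolated)
6 | methyl (1R,2S,3R,5R)-3-[(tert-butyldimethylsilyl)oxy]-2-methyl-5-(prop-1-en-2-yl)cyclopentane-1-carboxylate | C[C@@H]1[C@H](O[Si](C)(C)C(C)(C)C)C[C@@H](C(C)=C)[C@H]1C(=O)OC | intermediate
7 | [(1R,2S,3R,5R)-3-[(tert-butyldimethylsilyl)oxy]-2-methyl-5-(prop-1-en-2-yl)cyclopentyl]methanol | C[C@@H]1[C@H](O[Si](C)(C)C(C)(C)C)C[C@@H](C(C)=C)[C@H]1CO | intermediate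
8 | tert-butyl{[(1R,2S,3R,4R)-3-(iodomethyl)-2-methyl-4-(prop-1-en-2-yl)cyclopentyl]oxy}dimethylsilane | C[C@@H]1[C@H](O[Si](C)(C)C(C)(C)C)C[C@@H](C(C)=C)[C@H]1CI | intermediate
9 | dimethyl {4-[(1R,2S,3R,5R)-3-[(tert-butyldimethylsilyl)oxy]-2-methyl-5-(prop-1-en-2-yl)cyclopentyl]-2-oxobutyl}phosphonate | C[C@@H]1[C@H](O[Si](C)(C)C(C)(C)C)C[C@@H](C(C)=C)[C@H]1CCC(=O)CP(=O)(OC)OC | intermediate
10 | 5-[(1R,2S,3R,5R)-3-[(tert-butyldimethylsilyl)oxy]-2-methyl-5-(prop-1-en-2-yl)cyclopentyl]pent-1-en-3-one | C[C@@H]1[C@H](O[Si](C)(C)C(C)(C)C)C[C@@H](C(C)=C)[C@H]1CCC(=O)C=C | intermediate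
11 | (1S,2R,3aR,8aR)-2-[(tert-butyldimethylsilyl)oxy]-1,4-dimethyl-1,2,3,3a,8,8a-hexahydroazulen-6(7H)-one | C[C@@H]1[C@H](O[Si](C)(C)C(C)(C)C)C[C@@H]2[C@H]1CCC(=O)C=C2C | intermediate
12 | (1S,2R,3aR,8aR)-2-hydroxy-1,4-dimethyl-1,2,3,3a,8,8a-hexahydroazulen-6(7H)-one | C[C@@H]1[C@H](O)C[C@@H]2[C@H]1CCC(=O)C=C2C | intermediate
13 | (3aR,8aR)-1,4-dimethyl-3,3a,8,8a-tetrahydroazulen-6(7H)-one | CC1=CC[C@@H]2[C@H]1CCC(=O)C=C2C | intermediate
14 | trimethyl{[(3aR,8aR)-1,4,4-trimethyl-3,3a,4,7,8,8a-hexahydroazulen-6-yl]oxy}silane | CC1=CC[C@@H]2[C@H]1CCC(O[Si](C)(C)C)=CC2(C)C | intermediate (not isolated)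
15 | (3aR,5R,8aR)-5-[(dimethylamino)methyl]-1,4,4-trimethyl-3,3a,4,5,8,8a-hexahydroazulen-6(7H)-one | CC1=CC[C@@H]2[C@H]1CCC(=O)[C@@H](CN(C)C)C2(C)C | intermediate
16 | N,N,N-trimethylammonium iodide of 15 | CC1=CC[C@@H]2[C@H]1CCC(=O)[C@@H](C[N+](C)(C)C)C2(C)C.[I-] | intermediate (not isolated)
17 | (3aR,8aR)-1,4,4-trimethyl-5-methylidene-3,3a,4,5,8,8a-hexahydroazulen-6(7H)-one | CC1=CC[C@@H]2[C@H]1CCC(=O)C(=C)C2(C)C | intermediate
18 | bromomagnesium C5–C6 enolate of 19 | CC1=CC[C@@H]2[C@H]1CCC(O[Mg]Br)=C(CC=C)C2(C)C | intermediate (not isolated)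
19 | (3aR,5R,8aR)-1,4,4-trimethyl-5-(prop-2-en-1-yl)-3,3a,4,5,8,8a-hexahydroazulen-6(7H)-one | CC1=CC[C@@H]2[C@H]1CCC(=O)[C@H](CC=C)C2(C)C | intermediate
20 | (3aR,5R,6S,8aR)-1,4,4,6-tetramethyl-5-(prop-2-en-1-yl)-3,3a,4,5,6,7,8,8a-octahydroazulen-6-ol | CC1=CC[C@@H]2[C@H]1CC[C@](C)(O)[C@H](CC=C)C2(C)C | intermediate
21 | (E)-geranylacetone, (5E)-6,10-dimethylundeca-5,9-dien-2-one | CC(=O)CC/C=C(\C)CCC=C(C)C | starting material
22 | (5R,6R,9R)-5,6:9,10-diepoxy-6,10-dimethylundecan-2-one | CC(=O)CC[C@H]1O[C@]1(C)CC[C@H]1OC1(C)C | intermediate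
23 | lithium enolate of 22 at the methyl group | C=C(O[Li])CC[C@H]1O[C@]1(C)CC[C@H]1OC1(C)C | intermediate (not isolated)
24 | (6R,7R,10R)-1-(dimethylamino)-6,7:10,11-diepoxy-7,11-dimethyldodecan-3-one | CN(C)CCC(=O)CC[C@H]1O[C@]1(C)CC[C@H]1OC1(C)C | intermediate
25 | N,N,N-trimethylammonium iodide of 24 | C[N+](C)(C)CCC(=O)CC[C@H]1O[C@]1(C)CC[C@H]1OC1(C)C.[I-] | intermediate (not isolated)
26 | (6R,7R,10R)-6,7:10,11-diepoxy-7,11-dimethyldodec-1-en-3-one | C=CC(=O)CC[C@H]1O[C@]1(C)CC[C@H]1OC1(C)C | intermediate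
27 | (2E,7R,8R,11R)-7,8:11,12-diepoxy-1-[(3aR,5R,6S,8aR)-6-hydroxy-1,4,4,6-tetramethyl-3,3a,4,5,6,7,8,8a-octahydroazulen-5-yl]-8,12-dimethyltridec-2-en-4-one | CC1=CC[C@@H]2[C@H]1CC[C@](C)(O)[C@H](C/C=C/C(=O)CC[C@H]1O[C@]1(C)CC[C@H]1OC1(C)C)C2(C)C | intermediate
28 | (3Z)-triethylsilyl enol ether of 27 (C3=C4, OSiEt3 on C4, cis to C2) | CC1=CC[C@@H]2[C@H]1CC[C@](C)(O)[C@H](CC/C=C(\O[Si](CC)(CC)CC)CC[C@H]1O[C@]1(C)CC[C@H]1OC1(C)C)C2(C)C | intermediate
29 | trimethylsilyl ether of 28 at the tertiary carbinol | CC1=CC[C@@H]2[C@H]1CC[C@](C)(O[Si](C)(C)C)[C@H](CC/C=C(\O[Si](CC)(CC)CC)CC[C@H]1O[C@]1(C)CC[C@H]1OC1(C)C)C2(C)C | intermediate (not isolated)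
30 | bicyclic epoxonium triflate (oxepane closed, C5a–C9a epoxide held as trialkyloxonium, C3–OSiMe3) | CC1=CC[C@@H]2[C@H]1CC[C@](C)(O[Si](C)(C)C)[C@H](CC/C=C(\O[Si](CC)(CC)CC)CC[C@@H]1[C@@]3(C)CC[C@@H](O[Si](C)(C)C)C(C)(C)[O+]13)C2(C)C.[O-]S(=O)(=O)C(F)(F)F | intermediate (not isolated)
31 | bis(trimethylsilyl) ether of 32 | CC1=CC[C@@H]2[C@H]1CC[C@](C)(O[Si](C)(C)C)[C@H](CC[C@@H]1[C@@]3(C)CC[C@@H](O[Si](C)(C)C)C(C)(C)O[C@@H]3CCC1=O)C2(C)C | intermediate (not isolated)
32 | (3R,5aR,6R,9aR)-3-hydroxy-6-{2-[(3aR,5R,6S,8aR)-6-hydroxy-1,4,4,6-tetramethyl-3,3a,4,5,6,7,8,8a-octahydroazulen-5-yl]ethyl}-2,2,5a-trimethyloctahydro-1-benzoxepin-7(2H)-one | CC1=CC[C@@H]2[C@H]1CC[C@](C)(O)[C@H](CC[C@@H]1[C@@]3(C)CC[C@@H](O)C(C)(C)O[C@@H]3CCC1=O)C2(C)C | intermediate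
33 | (3R,5aR,6R,7S,9aR)-6-{2-[(3aR,5R,6S,8aR)-6-hydroxy-1,4,4,6-tetramethyl-3,3a,4,5,6,7,8,8a-octahydroazulen-5-yl]ethyl}-2,2,5a,7-tetramethyldecahydro-1-benzoxepine-3,7-diol (CNP0214586.1) | CC1=CC[C@@H]2[C@H]1CC[C@](C)(O)[C@H](CC[C@@H]1[C@@]3(C)CC[C@@H](O)C(C)(C)O[C@@H]3CC[C@]1(C)O)C2(C)C | target

**Totals.** Total step count: 22. Longest linear sequence: 19 steps (steps 1–15 and 19–22).

**Steps most likely to fail**

Step 21 (key step). What may go wrong: the internal silyl enol ether may be outrun by exo opening of the epoxonium ion to tetrahydrofuran or tetrahydropyran products, by a hydride shift to a ketone, or by simple desilylation on this large substrate. Fallback: cyclise before coupling. From 26, copper-catalysed addition of vinylmagnesium bromide in the presence of TMSCl should give the (Z)-trimethylsilyl enol ether F1. The same cascade on this small substrate, promoted by TBSOTf with 2,6-di-tert-butyl-4-methylpyridine, should give the bicyclic allyl ketone F2 as its C3 silyl ether, and ozonolysis (O3, then PPh3) the aldehyde F3. BF3·OEt2-mediated Mukaiyama aldol addition of enol ether 14 should give the β-hydroxy ketone F4, and mesylation with DBU elimination the exocyclic enone F5. Conjugate reduction with Stryker's reagent, with protonation of the copper enolate from the convex face, should give the diketone F6, and HF·pyridine the diketo alcohol F7. Double addition of MeCeCl2 as in steps 15 and 22 then rejoins the route at the target 33.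

Step 14. What may go wrong: proton transfer to enolate 18 with poor or reversed facial selectivity, which would give the C5 epimer. Fallback: if the accessible face proves to be the other one, the C5–C bond is formed last instead of the C5–H bond. From 14, methyllithium should liberate the lithium enolate F8, and C-allylation with allyl iodide from that same face should give 19 directly.

Step 12. What may go wrong: the cuprate may fail to add to the β,β-disubstituted, neopentyl-like enone carbon, leaving enone or giving 1,2-addition. Fallback: bring in the second methyl as a cyclopropane carbon. From 13, Corey–Chaykovsky cyclopropanation with dimethylsulfoxonium methylide should give the cyclopropyl ketone F9. Dissolving-metal reduction (Li, NH3) should cleave the exocyclic cyclopropane bond that overlaps with the carbonyl, and silylation of the resulting regiodefined lithium enolate (TMSCl, Et3N) rejoins the route at 14.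

**Further compounds**

F1 | step 21 | (Z)-trimethylsilyl enol ether from vinyl addition to 26 | C=CC/C=C(\O[Si](C)(C)C)CC[C@H]1O[C@]1(C)CC[C@H]1OC1(C)C
F2 | step 21 | (3R,5aR,6R,9aR)-3-[(tert-butyldimethylsilyl)oxy]-2,2,5a-trimethyl-6-(prop-2-en-1-yl)octahydro-1-benzoxepin-7(2H)-one | C=CC[C@@H]1[C@@]2(C)CC[C@@H](O[Si](C)(C)C(C)(C)C)C(C)(C)O[C@@H]2CCC1=O
F3 | step 21 | aldehyde from ozonolysis of F2 (C6–CH2CHO) | O=CC[C@@H]1[C@@]2(C)CC[C@@H](O[Si](C)(C)C(C)(C)C)C(C)(C)O[C@@H]2CCC1=O
F4 | step 21 | β-hydroxy ketone from aldol addition of 14 to F3 (mixture at the carbinol carbon and at C5 of the azulenone) | CC1=CC[C@@H]2[C@H]1CCC(=O)C(C(O)C[C@@H]1[C@@]3(C)CC[C@@H](O[Si](C)(C)C(C)(C)C)C(C)(C)O[C@@H]3CCC1=O)C2(C)C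
F5 | step 21 | exocyclic enone from dehydration of F4 (alkene geometry inconsequential) | CC1=CC[C@@H]2[C@H]1CCC(=O)C(=CC[C@@H]1[C@@]3(C)CC[C@@H](O[Si](C)(C)C(C)(C)C)C(C)(C)O[C@@H]3CCC1=O)C2(C)C
F6 | step 21 | diketone with (5R) azulenone centre and C3 silyl ether | CC1=CC[C@@H]2[C@H]1CCC(=O)[C@H](CC[C@@H]1[C@@]3(C)CC[C@@H](O[Si](C)(C)C(C)(C)C)C(C)(C)O[C@@H]3CCC1=O)C2(C)C
F7 | step 21 | diketo alcohol from desilylation of F6 | CC1=CC[C@@H]2[C@H]1CCC(=O)[C@H](CC[C@@H]1[C@@]3(C)CC[C@@H](O)C(C)(C)O[C@@H]3CCC1=O)C2(C)C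
F8 | step 14 | lithium C5–C6 enolate from 14 | CC1=CC[C@@H]2[C@H]1CCC(O[Li])=CC2(C)C
F9 | step 12 | cyclopropyl ketone from cyclopropanation of 13 (methylene on the convex face) | CC1=CC[C@@H]2[C@H]1CCC(=O)[C@H]1C[C@@]21C
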